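**Remark on the chemistry:** the target has no stereocentre and no configurationally stable axis, so it is one achiral compound and no step has to set configuration.

## Retrosynthetic overview

1. Target 22 ⇐ O-demethylation, ArNH2 → ArI, ArNO2 → ArNH2 ⇐ SNAr of the ring-B phenol 16 on 4-bromo-1-fluoro-2-nitrobenzene 17 (ring C is attached last, on the C2 oxygen).
2. Feature used: the central ring B carries oxygen on C1 and C2, bromine on C3, C4 and C5 and hydrogen on C6. C3–C6 map onto the diene carbons of 3,4,5-tribromo-2-pyrone 6; C1–C2 with both oxygens map onto the ketene acetal 12, which already carries ring A on the C1 oxygen.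
3. 16 ⇐ 6 + 12 by [4+2] cycloaddition, loss of CO2 and loss of silanol (forms ring-B bonds C1–C6 and C2–C3).
4. 6 ⇐ 4-hydroxy-2-pyrone (bromination at C3/C5, then OH → Br at C4) ⇐ methyl acetoacetate + methyl formate; 12 ⇐ aryloxyacetic acid 10 ⇐ 4-bromo-2-methoxyphenol + bromoacetic acid.
5. Ring order: rings A and C are bought as arenes; ring B is the only ring formed, in step 7.

Key step: step 7

## Route

Step 1
Reactants: 1 methyl acetoacetate; 2 methyl formate
Product: 4 4-hydroxy-2H-pyran-2-one, via formyl keto ester 3 (not isolated)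
Conditions: NaH, THF, 0 °C; n-BuLi, 0 °C; HCO2Me, −78 → 0 °C; aq. HCl; then TsOH (cat.), PhMe, reflux (−MeOH)
Reagents that add atoms: none
Why: γ-Acylation of the acetoacetate dianion (Weiler dianion Claisen condensation) followed by acid-catalysed enol lactonisation is the standard entry to 4-hydroxy-2-pyrones, and the formate ester leaves hydrogen on C6.

Step 2
Reactants: 4 4-hydroxy-2H-pyran-2-one
Product: 5 3,5-dibromo-4-hydroxy-2H-pyran-2-one
Conditions: Br2 (2.1 equiv), AcOH, rt → 50 °C
Reagents that add atoms: bromine, BrBr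
Why: Electrophilic bromination of a 4-hydroxy-2-pyrone takes place at its two nucleophilic enol-type carbons C3 and C5, and any bromine adduct across C5=C6 should revert to the substitution product by loss of HBr.

Step 3
Reactants: 5 3,5-dibromo-4-hydroxy-2H-pyran-2-one
Product: 6 3,4,5-tribromo-2H-pyran-2-one
Conditions: POBr3 (1.5 equiv), DMF (cat.), PhMe, 90 °C
Reagents that add atoms: phosphorus oxybromide, O=P(Br)(Br)Br
Why: Deoxybromination of a vinylogous acid (O-phosphorylation, then addition–elimination of bromide at C4), as used for 4-hydroxy-6-methyl-2-pyrone and 4-hydroxycoumarins, installs the C4 bromine that electrophilic bromination cannot place on this electrophilic carbon.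

Step 4
Reactants: 7 4-bromo-2-methoxyphenol
Product: 8 2,4-dibromo-6-methoxyphenol
Conditions: NBS (1.05 equiv), i-Pr2NH (10 mol %), CH2Cl2, 0 °C → rt
Reagents that add atoms: N-bromosuccinimide, O=C1CCC(=O)N1Br
Why: Amine-mediated ortho-bromination of a phenol should deliver bromine to C6, the only free position ortho or para to the hydroxyl, in preference to the position para to the methoxy group.

Step 5
Reactants: 8 2,4-dibromo-6-methoxyphenol; 9 bromoacetic acid
Product: 10 2-(2,4-dibromo-6-methoxyphenoxy)acetic acid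
Conditions: NaOH (aq.), H2O, 100 °C; then HCl to pH 1
Reagents that add atoms: none
Why: Williamson O-alkylation of the phenoxide with bromoacetate is the classical aryloxyacetic acid synthesis and is routine for 2,6-disubstituted halophenols.

Step 6
Reactants: 10 2-(2,4-dibromo-6-methoxyphenoxy)acetic acid
Product: 12 2-(2,4-dibromo-6-methoxyphenoxy)-1,1-bis(trimethylsilyloxy)ethene, via trimethylsilyl ester 11 (not isolated)
Conditions: LiHMDS (1.0 equiv), TMSCl (1.05 equiv), THF, 0 °C → rt; then TMSCl (1.3 equiv), LiHMDS (1.1 equiv), −78 °C → rt; hexane, filtration under Ar; used crude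
Reagents that add atoms: chlorotrimethylsilane, C[Si](C)(C)Cl
Why: Silylation of the carboxylate and kinetic enolisation of the silyl ester with in situ O-silylation is the Ainsworth-type preparation of bis(silyl) ketene acetals, and LiHMDS in place of LDA is too weak a base to metalate the ring proton flanked by two bromines.

Step 7
Reactants: 6 3,4,5-tribromo-2H-pyran-2-one; 12 2-(2,4-dibromo-6-methoxyphenoxy)-1,1-bis(trimethylsilyloxy)ethene (1.5 equiv)
Product: 16 2,3,4-tribromo-6-(2,4-dibromo-6-methoxyphenoxy)phenol, via bicyclic lactone 13 (not isolated), via cyclohexadiene 14 (not isolated), via aryl silyl ether 15 (not isolated)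
Conditions: PhMe, 60 → 110 °C (sealed tube); then 1 M HCl, THF, rt
Reagents that add atoms: none
Why: Proposed new method: the two silyloxy groups make the aryloxy-bearing CH carbon of 12 the nucleophilic terminus, which should bond to C6 of pyrone 6 (the unhindered, electrophilic diene terminus) while the acetal carbon bonds to C3 in a concerted asynchronous or stepwise zwitterionic inverse-demand [4+2] to give bridged lactone 13; retro-[4+2] loss of CO2 gives diene 14, whose only possible 1,2-elimination (H from the aryloxy carbon, silanol from the acetal carbon) aromatises it to silyl ether 15, which the acidic work-up hydrolyses to 16. The closest known reaction type is the Diels–Alder/decarboxylation/alcohol-elimination benzannulation of 3-bromo-, 3,5-dibromo- and 3-carbomethoxy-2-pyrones with enol ethers and ketene acetals; new here are the fully brominated C3–C5 diene and the O-aryl bis(silyl) ketene acetal. Ring B is closed as a six-membered carbocycle by this intermolecular [4+2] cycloaddition, which forms the ring-B C1–C6 and C2–C3 bonds. No stereocentre survives, because the sp3 centres of 13 are erased on aromatisation, so endo/exo selectivity is irrelevant. The step needs regioselectivity (aryloxy carbon next to C6–H, acetal oxygen next to C3–Br), which the matched polarity of the two partners secures, and chemoselectivity for cycloaddition over addition–elimination at the C4 bromide, which the non-polar solvent, the absence of Lewis acid or fluoride and the shielding of C4 by its two bromine neighbours should favour.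

Step 8
Reactants: 16 2,3,4-tribromo-6-(2,4-dibromo-6-methoxyphenoxy)phenol; 17 4-bromo-1-fluoro-2-nitrobenzene
Product: 18 1,2,3-tribromo-4-(4-bromo-2-nitrophenoxy)-5-(2,4-dibromo-6-methoxyphenoxy)benzene
Conditions: K2CO3, DMF, 70 °C
Reagents that add atoms: none
Why: SNAr (addition–elimination through a Meisenheimer complex) of the phenoxide on the fluoride ortho to nitro is reliable even for 2,6-disubstituted bromophenoxides, and the unactivated aryl bromides do not react.

Step 9
Reactants: 18 1,2,3-tribromo-4-(4-bromo-2-nitrophenoxy)-5-(2,4-dibromo-6-methoxyphenoxy)benzene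
Product: 19 5-bromo-2-[2,3,4-tribromo-6-(2,4-dibromo-6-methoxyphenoxy)phenoxy]aniline
Conditions: Fe powder, AcOH/EtOH, 70 °C
Reagents that add atoms: none
Why: Béchamp reduction reduces the nitro group by electron transfer and does not hydrogenolyse C–Br bonds, which catalytic hydrogenation would put at risk.

Step 10
Reactants: 19 5-bromo-2-[2,3,4-tribromo-6-(2,4-dibromo-6-methoxyphenoxy)phenoxy]aniline
Product: 21 1,2,3-tribromo-4-(4-bromo-2-iodophenoxy)-5-(2,4-dibromo-6-methoxyphenoxy)benzene, via diazonium hydrogensulfate 20 (not isolated)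
Conditions: NaNO2, H2SO4/AcOH, 0–5 °C; then KI, H2O, 0 °C → rt
Reagents that add atoms: potassium iodide, [K+].[I-]
Why: Diazotisation and iodo-dediazoniation (Sandmeyer-type, no copper needed) replaces NH2 by iodine at the same carbon, and Pschorr-type cyclisation has no site because both ring-B positions flanking the ether oxygen are substituted.

Step 11
Reactants: 21 1,2,3-tribromo-4-(4-bromo-2-iodophenoxy)-5-(2,4-dibromo-6-methoxyphenoxy)benzene
Product: 22 Bromoiesol B, 3,5-dibromo-2-[3,4,5-tribromo-2-(4-bromo-2-iodophenoxy)phenoxy]phenol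
Conditions: BBr3 (3 equiv), CH2Cl2, −78 °C → rt; H2O
Reagents that add atoms: none
Why: Boron tribromide cleavage of the aryl methyl ether (Lewis acid complexation, bromide attack on methyl) leaves diaryl ethers, aryl bromides and the aryl iodide untouched.

## Compound list

1 | methyl acetoacetate | CC(=O)CC(=O)OC | starting material
2 | methyl formate | COC=O | starting material
3 | methyl (Z)-5-hydroxy-3-oxopent-4-enoate (enol of methyl 3,5-dioxopentanoate) | O/C=C\C(=O)CC(=O)OC | intermediate
4 | 4-hydroxy-2H-pyran-2-one | O=C1C=C(O)C=CO1 | intermediate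
5 | 3,5-dibromo-4-hydroxy-2H-pyran-2-one | O=C1OC=C(Br)C(O)=C1Br | intermediate
6 | 3,4,5-tribromo-2H-pyran-2-one | O=C1OC=C(Br)C(Br)=C1Br | intermediate
7 | 4-bromo-2-methoxyphenol | COc1cc(Br)ccc1O | starting material
8 | 2,4-dibromo-6-methoxyphenol | COc1cc(Br)cc(Br)c1O | intermediate
9 | bromoacetic acid | OC(=O)CBr | starting material
10 | 2-(2,4-dibromo-6-methoxyphenoxy)acetic acid | COc1cc(Br)cc(Br)c1OCC(=O)O | intermediate
11 | trimethylsilyl 2-(2,4-dibromo-6-methoxyphenoxy)acetate | COc1cc(Br)cc(Br)c1OCC(=O)O[Si](C)(C)C | intermediate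
12 | 2-(2,4-dibromo-6-methoxyphenoxy)-1,1-bis(trimethylsilyloxy)ethene | C[Si](C)(C)OC(O[Si](C)(C)C)=COc1c(Br)cc(Br)cc1OC | intermediate
13 | 4,5,6-tribromo-7-(2,4-dibromo-6-methoxyphenoxy)-8,8-bis(trimethylsilyloxy)-2-oxabicyclo[2.2.2]oct-5-en-3-one (diastereomer mixture, racemic) | O=C1OC2C(Br)=C(Br)C1(Br)C(O[Si](C)(C)C)(O[Si](C)(C)C)C2Oc1c(Br)cc(Br)cc1OC | intermediate
14 | 1,2,3-tribromo-5-(2,4-dibromo-6-methoxyphenoxy)-6,6-bis(trimethylsilyloxy)cyclohexa-1,3-diene (racemic) | BrC1=C(Br)C(Br)=CC(Oc2c(Br)cc(Br)cc2OC)C1(O[Si](C)(C)C)O[Si](C)(C)C | intermediate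
15 | [2,3,4-tribromo-6-(2,4-dibromo-6-methoxyphenoxy)phenoxy]trimethylsilane | COc1cc(Br)cc(Br)c1Oc1cc(Br)c(Br)c(Br)c1O[Si](C)(C)C | intermediate
16 | 2,3,4-tribromo-6-(2,4-dibromo-6-methoxyphenoxy)phenol | COc1cc(Br)cc(Br)c1Oc1cc(Br)c(Br)c(Br)c1O | intermediate
17 | 4-bromo-1-fluoro-2-nitrobenzene | O=[N+]([O-])c1cc(Br)ccc1F | starting material
18 | 1,2,3-tribromo-4-(4-bromo-2-nitrophenoxy)-5-(2,4-dibromo-6-methoxyphenoxy)benzene | COc1cc(Br)cc(Br)c1Oc1cc(Br)c(Br)c(Br)c1Oc1ccc(Br)cc1[N+](=O)[O-] | intermediate
19 | 5-bromo-2-[2,3,4-tribromo-6-(2,4-dibromo-6-methoxyphenoxy)phenoxy]aniline | COc1cc(Br)cc(Br)c1Oc1cc(Br)c(Br)c(Br)c1Oc1ccc(Br)cc1N | intermediate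
20 | 5-bromo-2-[2,3,4-tribromo-6-(2,4-dibromo-6-methoxyphenoxy)phenoxy]benzenediazonium hydrogensulfate | COc1cc(Br)cc(Br)c1Oc1cc(Br)c(Br)c(Br)c1Oc1ccc(Br)cc1[N+]#N.OS(=O)(=O)[O-] | intermediate
21 | 1,2,3-tribromo-4-(4-bromo-2-iodophenoxy)-5-(2,4-dibromo-6-methoxyphenoxy)benzene | COc1cc(Br)cc(Br)c1Oc1cc(Br)c(Br)c(Br)c1Oc1ccc(Br)cc1I | intermediate
22 | Bromoiesol B, 3,5-dibromo-2-[3,4,5-tribromo-2-(4-bromo-2-iodophenoxy)phenoxy]phenol | Oc1cc(Br)cc(Br)c1Oc1cc(Br)c(Br)c(Br)c1Oc1ccc(Br)cc1I | target

## Step count and risks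

Total step count: 11. Longest linear sequence: 8 steps (steps 4, 5, 6, 7, 8, 9, 10, 11; the pyrone branch through steps 1, 2, 3 and 7–11 is equally long).

**Steps most likely to fail**

1. Step 7 (proposed new method). The ketene acetal may attack C4 of the pyrone by addition–elimination with loss of bromide, may add once at C6 without closing the crowded C2–C3 bond, or may be consumed by the silanol that is released, so that no benzannulation occurs. The fallback uses known chemistry, sets out from 8 and 17 and returns to the route at 16. SNAr of the phenoxide of 8 on 17 (K2CO3, DMF, 80 °C) should give 1,5-dibromo-2-(4-bromo-2-nitrophenoxy)-3-methoxybenzene F1, in which the bromine para to the new ether oxygen is the future ring-B C4 bromine. Fe/AcOH reduction should give 5-bromo-2-(2,4-dibromo-6-methoxyphenoxy)aniline F2. NBS (2 equiv, MeCN, 0 °C) should brominate the far more activated aniline ring ortho and para to nitrogen, on both sides of the bromine already present, to give 2,3,4-tribromo-6-(2,4-dibromo-6-methoxyphenoxy)aniline F3. Diazotisation (NaNO2, H2SO4/AcOH, 0 °C) to 2,3,4-tribromo-6-(2,4-dibromo-6-methoxyphenoxy)benzenediazonium hydrogensulfate F4 and copper-mediated hydroxy-dediazoniation (Cu2O, Cu(NO3)2, H2O, rt) should then give 16.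

2. Step 6. The amide base may attack silicon of the silyl ester instead of enolising it, the α-aryloxy enolate may undergo aryl migration before it is trapped, or the hydrolysis-prone bis(silyl) acetal may revert to the acid on handling. The fallback sets out from 8 and returns at 16, using an ordinary ester enolate and an acid-labile oxygen substituent. Alkylation of 8 with tert-butyl bromoacetate (K2CO3, acetone, reflux) should give tert-butyl 2-(2,4-dibromo-6-methoxyphenoxy)acetate F5. LiHMDS/TMSCl (THF, −78 °C) should convert it into the mixed ketene acetal 1-tert-butoxy-2-(2,4-dibromo-6-methoxyphenoxy)-1-(trimethylsilyloxy)ethene F6. Heating F6 with 6 in toluene as in step 7 would pass through the bicyclic lactone 4,5,6-tribromo-8-tert-butoxy-7-(2,4-dibromo-6-methoxyphenoxy)-8-(trimethylsilyloxy)-2-oxabicyclo[2.2.2]oct-5-en-3-one F7 and, after loss of CO2, the cyclohexadiene 1,2,3-tribromo-6-tert-butoxy-5-(2,4-dibromo-6-methoxyphenoxy)-6-(trimethylsilyloxy)cyclohexa-1,3-diene F8. F8 aromatises either by loss of tert-butanol to 15 or by loss of silanol to 1,2,3-tribromo-4-tert-butoxy-5-(2,4-dibromo-6-methoxyphenoxy)benzene F9. TFA in CH2Cl2 should cleave both to 16 without touching the ring-A methyl ether.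

3. Step 3. The strongly acidic enol, flanked by two bromines, may resist phosphorylation, or the hot phosphoryl bromide may open or degrade the electron-poor lactone before bromide exchange at C4 is complete. The fallback sets out from 5 and returns at 6, separating activation from substitution. Tf2O/pyridine (CH2Cl2, −78 → 0 °C) should give 3,5-dibromo-2-oxo-2H-pyran-4-yl trifluoromethanesulfonate F10, and LiBr in acetone at rt should displace the triflate by addition–elimination at C4 to give 6.

## Further compounds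

F1 | step 7 | 1,5-dibromo-2-(4-bromo-2-nitrophenoxy)-3-methoxybenzene | COc1cc(Br)cc(Br)c1Oc1ccc(Br)cc1[N+](=O)[O-]
F2 | step 7 | 5-bromo-2-(2,4-dibromo-6-methoxyphenoxy)aniline | COc1cc(Br)cc(Br)c1Oc1ccc(Br)cc1N
F3 | step 7 | 2,3,4-tribromo-6-(2,4-dibromo-6-methoxyphenoxy)aniline | COc1cc(Br)cc(Br)c1Oc1cc(Br)c(Br)c(Br)c1N
F4 | step 7 | 2,3,4-tribromo-6-(2,4-dibromo-6-methoxyphenoxy)benzenediazonium hydrogensulfate | COc1cc(Br)cc(Br)c1Oc1cc(Br)c(Br)c(Br)c1[N+]#N.OS(=O)(=O)[O-]
F5 | step 6 | tert-butyl 2-(2,4-dibromo-6-methoxyphenoxy)acetate | COc1cc(Br)cc(Br)c1OCC(=O)OC(C)(C)C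
F6 | step 6 | 1-tert-butoxy-2-(2,4-dibromo-6-methoxyphenoxy)-1-(trimethylsilyloxy)ethene | CC(C)(C)OC(O[Si](C)(C)C)=COc1c(Br)cc(Br)cc1OC
F7 | step 6 | 4,5,6-tribromo-8-tert-butoxy-7-(2,4-dibromo-6-methoxyphenoxy)-8-(trimethylsilyloxy)-2-oxabicyclo[2.2.2]oct-5-en-3-one | O=C1OC2C(Br)=C(Br)C1(Br)C(OC(C)(C)C)(O[Si](C)(C)C)C2Oc1c(Br)cc(Br)cc1OC
F8 | step 6 | 1,2,3-tribromo-6-tert-butoxy-5-(2,4-dibromo-6-methoxyphenoxy)-6-(trimethylsilyloxy)cyclohexa-1,3-diene | BrC1=C(Br)C(Br)=CC(Oc2c(Br)cc(Br)cc2OC)C1(OC(C)(C)C)O[Si](C)(C)C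
F9 | step 6 | 1,2,3-tribromo-4-tert-butoxy-5-(2,4-dibromo-6-methoxyphenoxy)benzene | COc1cc(Br)cc(Br)c1Oc1cc(Br)c(Br)c(Br)c1OC(C)(C)C
F10 | step 3 | 3,5-dibromo-2-oxo-2H-pyran-4-yl trifluoromethanesulfonate | O=C1OC=C(Br)C(OS(=O)(=O)C(F)(F)F)=C1Br
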